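**Plan**

Atom labels follow carotenoid numbering: ring carbons C2–C6, C1 the hydroxyisopropyl carbon on C2, C7 the first polyene carbon on C6, and primed numbers for the acyclic half.
Cuts, in retrosynthetic order: C11=C12 and C11'=C12' (Wittig, C15 + C10 + C15); C9–C10 and C7=C8; both C1–CH3 bonds; C5–O; ring bond C2–C3; and last C2–C5/C2–C6 of a cyclopropane together with the ester bond at C1.
Enabling feature: C1 and C7 stand cis on the adjacent ring carbons C2 and C6 and can be tied into one γ-lactone, C3 and C4 are bare methylenes, and the C5 carbinol is a hydrated C4=C5 alkene. Ring bond C2–C3 can therefore come from the vinyl terminus of a lactone-fused vinylcyclopropane whose C2–C5 bond is given up.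
Forward: lactone and cyclopropane close in one carbene addition, the three-membered ring grows to the cyclopentene, and two methyl groups open the lactone. The chain then runs C10, C13, C15 and finally C40, by union with a C25 aldehyde made from pseudoionone and the C10 dialdehyde.
Stereochemistry: C6 comes from the chiral rhodium carboxamidate, C2 is re-set by the cis ring-fusion constraint in the key step, and C5 comes from convex-face oxygenation of the bicycle. Alkene geometry comes from the E-enynol, E-selective olefinations and thermal equilibration.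

Key step: step 5

Remark on the chemistry: pseudoionone is taken as its (3E,5E) isomer, and any 5Z material in the commercial product is assumed to be removed when salt 22 is recrystallised.

**Route**

Step 1
Reactants: 1 (2E)-3-methylpent-2-en-4-yn-1-ol
Product: 2 (2E)-3-methylpenta-2,4-dien-1-ol
Conditions: H2 (1 atm), Pd/CaCO3 poisoned with Pb(OAc)2, quinoline, EtOAc/hexane, 0 °C to rt, stopped after 1 equiv H2
Reagents that add atoms: none
Why: Lindlar-type semihydrogenation halts a terminal alkyne at the alkene on the poisoned surface, and the existing E trisubstituted alkene should stay untouched if uptake is stopped at one equivalent.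

Step 2
Reactants: 2 (2E)-3-methylpenta-2,4-dien-1-ol; 3 2,2,6-trimethyl-4H-1,3-dioxin-4-one
Product: 5 (2E)-3-methylpenta-2,4-dien-1-yl 3-oxobutanoate, via acetylketene 4 (not isolated)
Conditions: xylenes, 130 °C, acetone distilled off
Reagents that add atoms: none
Why: Thermal retro-hetero-Diels–Alder cleavage of the dioxinone releases acetylketene, which the primary allylic alcohol should trap quickly (acetoacetylation) during a heating period too short to harm the diene.

Step 3
Reactants: 5 (2E)-3-methylpenta-2,4-dien-1-yl 3-oxobutanoate
Product: 7 (2E)-3-methylpenta-2,4-dien-1-yl diazoacetate, via diazoacetoacetate 6 (not isolated)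
Conditions: 4-AcNHC6H4SO2N3, Et3N, MeCN, rt; then LiOH, H2O, rt
Reagents that add atoms: 4-acetamidobenzenesulfonyl azide, CC(=O)Nc1ccc(cc1)S(=O)(=O)N=[N+]=[N-]
Why: Regitz diazo transfer to the active methylene followed by hydroxide-induced deacetylation is the standard entry to allylic diazoacetates, and neither stage affects the diene.

Step 4
Reactants: 7 (2E)-3-methylpenta-2,4-dien-1-yl diazoacetate
Product: 8 (1S,5R,6S)-6-ethenyl-6-methyl-3-oxabicyclo[3.1.0]hexan-2-one (vinyl exo, methyl endo)
Conditions: Rh2(5S-MEPY)4 (1 mol %; MEPY = methyl 2-oxopyrrolidine-5-carboxylate), CH2Cl2, reflux, slow addition of 7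
Reagents that add atoms: none
Why: In this catalytic asymmetric intramolecular cyclopropanation of an allylic diazoacetate, carbene transfer from the chiral divalent rhodium carboxamidate to the nearer, more electron-rich trisubstituted alkene forms C2–C5 and C2–C6 and closes the lactone at once; it is stereospecific (the methyl cis to CH2O in 7 becomes endo, the vinyl exo), and by analogy with 3-methylbut-2-enyl diazoacetate the 5S ligand set should give the (1S,5R) ring fusion.

Step 5
Reactants: 8 (1S,5R,6S)-6-ethenyl-6-methyl-3-oxabicyclo[3.1.0]hexan-2-one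
Product: 9 (3aR,6aR)-4-methyl-3,3a,6,6a-tetrahydro-1H-cyclopenta[c]furan-1-one (cis-fused)
Conditions: flash vacuum pyrolysis, ca. 550 °C, ca. 0.01 mbar, quartz tube conditioned with PbCO3, cold trap −78 °C
Reagents that add atoms: none
Why: Homolysis of cyclopropane bond C2–C5, the weakest one because it leaves an allyl radical (C5–C4–C3) and a radical at C2 conjugated with the lactone carbonyl C1, is followed by bonding of C2 to the allyl terminus C3, a net 1,3-carbon shift that moves the alkene to C4=C5. This is the thermal vinylcyclopropane-to-cyclopentene rearrangement, established for 6-vinylbicyclo[3.1.0]hexan-2-ones and their 3-oxa (lactone) analogues made by intramolecular carbene addition to dienes. The five-membered ring closes by coupling of the two ends of a 1,5-diradical whose allyl part holds C6 and C3 cis about C4–C5, whereas diradicals with the other allyl geometry can only fall back to the cyclopropane and try again. C6 keeps all four of its bonds, and the re-formed stereocentre C2 is fixed by the ring, because the bridge C5–C4–C3 hangs from C6 and can reach C2 only on the face that gives the cis-fused bicyclo[3.3.0] lactone, so the enantiopurity of step 4 should carry over to both fusion carbons. The step needs cleavage of C2–C5 rather than C5–C6, which the carbonyl on C2 secures, and it needs ring expansion to outrun hydrogen shifts: the homodienyl shift requires the vinyl group cis to the C7 methylene and is closed to the exo-vinyl isomer derived from the E-dienol, and the lactone ring holds the carbonyl oxygen away from the endo methyl so that the enolene-type shift of cis-alkyl cyclopropyl esters has no workable geometry. Short contact time and the base-conditioned tube should limit leakage through the endo epimer and acid-induced opening.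

Step 6
Reactants: 9 (3aR,6aR)-4-methyl-3,3a,6,6a-tetrahydro-1H-cyclopenta[c]furan-1-one
Product: 11 (3aS,4R,6aR)-4-hydroxy-4-methylhexahydro-1H-cyclopenta[c]furan-1-one, via tertiary hydroperoxide 10 (not isolated)
Conditions: Co(acac)2 (20 mol %), PhSiH3, O2 (1 atm), THF, rt; then PPh3
Reagents that add atoms: dioxygen, O=O
Why: In the Mukaiyama hydration, hydrogen-atom transfer places H on C4 and leaves the tertiary C5 radical (Markovnikov sense), which O2 should intercept on the convex face of the cis-bicyclo[3.3.0] lactone, the face of the ring-fusion hydrogens, so that the C5 oxygen ends up trans and the C5 methyl cis to C1 and C7, after which PPh3 reduces the hydroperoxide.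

Step 7
Reactants: 11 (3aS,4R,6aR)-4-hydroxy-4-methylhexahydro-1H-cyclopenta[c]furan-1-one
Product: 12 (1R,2S,3R)-2-(hydroxymethyl)-3-(2-hydroxypropan-2-yl)-1-methylcyclopentan-1-ol
Conditions: MeLi, CeCl3 (5 equiv each), THF, −78 to 0 °C; then aq NH4Cl
Reagents that add atoms: methyllithium, [Li]C
Why: Double addition of a methyl organometallic to a lactone turns C1 into the dimethyl carbinol and frees C7 as the primary alcohol, and the weakly basic organocerium reagent favours addition over enolisation, so that C2, alpha to the carbonyl throughout the addition, should not epimerise.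

Step 8
Reactants: 12 (1R,2S,3R)-2-(hydroxymethyl)-3-(2-hydroxypropan-2-yl)-1-methylcyclopentan-1-ol
Product: 13 tris(triethylsilyl) ether of 12 (configuration unchanged)
Conditions: Et3SiOTf, 2,6-lutidine, CH2Cl2, 0 °C to rt
Reagents that add atoms: triethylsilyl trifluoromethanesulfonate, CC[Si](CC)(CC)OS(=O)(=O)C(F)(F)F
Why: Silylation with a silyl triflate and lutidine is strong enough for tertiary alcohols, and capping both carbinols removes the later risks of retro-aldol cleavage across C5–C6, of lactol formation with over-oxidation, and of oxa-Michael closure from the C1 hydroxyl.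

Step 9
Reactants: 13 tris(triethylsilyl) ether of 12
Product: 14 (1R,2R,5R)-2-methyl-2-(triethylsilyloxy)-5-[2-(triethylsilyloxy)propan-2-yl]cyclopentane-1-carbaldehyde
Conditions: (COCl)2, DMSO, CH2Cl2, −78 to −40 °C; then iPr2NEt, −78 to −20 °C; cold pH 7 buffer
Reagents that add atoms: none
Why: Swern oxidation applied directly to a silyl ether is known to convert only unhindered primary triethylsilyl ethers into aldehydes while tertiary ones stay on, and the bulky amine at low temperature should spare the C6 stereocentre.

Step 10
Reactants: 14 (1R,2R,5R)-2-methyl-2-(triethylsilyloxy)-5-[2-(triethylsilyloxy)propan-2-yl]cyclopentane-1-carbaldehyde; 15 dimethyl (2-oxopropyl)phosphonate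
Product: 16 (3E)-4-{(1R,2R,5R)-2-methyl-2-(triethylsilyloxy)-5-[2-(triethylsilyloxy)propan-2-yl]cyclopentyl}but-3-en-2-one
Conditions: LiCl, iPr2NEt, MeCN, rt
Reagents that add atoms: none
Why: Under Masamune–Roush conditions for the Horner–Wadsworth–Emmons olefination, lithium chelation makes the ketophosphonate acidic enough for a tertiary amine, so the epimerisable β-silyloxy aldehyde never meets a strong base, and the stabilised reagent should give the E C7=C8 alkene.

Step 11
Reactants: 16 (3E)-4-{(1R,2R,5R)-2-methyl-2-(triethylsilyloxy)-5-[2-(triethylsilyloxy)propan-2-yl]cyclopentyl}but-3-en-2-one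
Product: 17 (1E)-1-{(1R,2R,5R)-2-methyl-2-(triethylsilyloxy)-5-[2-(triethylsilyloxy)propan-2-yl]cyclopentyl}-3-methylpenta-1,4-dien-3-ol (both epimers at the new carbinol carbon C9)
Conditions: CH2=CHMgBr, THF, −78 to −20 °C; then aq NH4Cl
Reagents that add atoms: vinylmagnesium bromide, C=C[Mg]Br
Why: Grignard 1,2-addition is the routine outcome for ionone-type enones with a hindered β-carbon, and the uncontrolled C9 centre does not matter because it becomes sp2 in step 12.

Step 12
Reactants: 17 (1E)-1-{(1R,2R,5R)-2-methyl-2-(triethylsilyloxy)-5-[2-(triethylsilyloxy)propan-2-yl]cyclopentyl}-3-methylpenta-1,4-dien-3-ol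
Product: 19 {(2E,4E)-5-[(1R,2R,5R)-2-hydroxy-5-(2-hydroxypropan-2-yl)-2-methylcyclopentyl]-3-methylpenta-2,4-dien-1-yl}triphenylphosphonium bromide, via bis-silyl phosphonium salt 18 (not isolated)
Conditions: PPh3·HBr (1.25 equiv), MeOH, 0 °C to rt
Reagents that add atoms: triphenylphosphine hydrobromide, [Br-].c1ccc(cc1)[PH+](c1ccccc1)c1ccccc1
Why: In this phosphonium salt formation from a vinyl carbinol with allylic transposition (SN1 type), the doubly allylic C9 alcohol ionises far more readily than any saturated carbinol, PPh3 captures the pentadienyl cation irreversibly at the unhindered terminus C11 to give mainly the 9E salt with the adjacent C6–H centre expected to survive as it does in α-ionone-type end groups, and the excess acid in methanol then solvolyses both silyl ethers.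

Step 13
Reactants: 20 pseudoionone, (3E,5E)-6,10-dimethylundeca-3,5,9-trien-2-one
Product: 21 (4E,6E)-3,7,11-trimethyldodeca-1,4,6,10-tetraen-3-ol (racemic)
Conditions: CH2=CHMgBr, THF, −20 to 0 °C; then aq NH4Cl
Reagents that add atoms: vinylmagnesium bromide, C=C[Mg]Br
Why: Grignard 1,2-addition to the dienone is the standard C13 to C15 homologation of ionone-type ketones, and the racemic carbinol centre is erased in step 14.

Step 14
Reactants: 21 (4E,6E)-3,7,11-trimethyldodeca-1,4,6,10-tetraen-3-ol
Product: 22 [(2E,4E,6E)-3,7,11-trimethyldodeca-2,4,6,10-tetraen-1-yl]triphenylphosphonium bromide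
Conditions: PPh3·HBr, MeOH, rt; recrystallisation
Reagents that add atoms: triphenylphosphine hydrobromide, [Br-].c1ccc(cc1)[PH+](c1ccccc1)c1ccccc1
Why: Phosphonium salt formation from a vinyl carbinol with allylic transposition should deliver phosphorus to the primary terminus of the extended allylic cation, the mild acid should leave the remote trisubstituted alkene uncyclised, and recrystallisation should enrich the all-E salt.

Step 15
Reactants: 22 [(2E,4E,6E)-3,7,11-trimethyldodeca-2,4,6,10-tetraen-1-yl]triphenylphosphonium bromide; 23 (2E,4E,6E)-2,7-dimethylocta-2,4,6-trienedial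
Product: 25 apo-12'-lycopenal (all-E C25 aldehyde), via acyclic C15 ylide 24 (not isolated)
Conditions: NaOMe added slowly, 23 in excess (2.5 equiv), CH2Cl2/MeOH, 0 °C to rt, dark; then heptane, reflux; crystallisation
Reagents that add atoms: none
Why: In this Wittig olefination the excess of the symmetrical dialdehyde and the lower electrophilicity of the longer polyenal should favour single condensation, and the E/Z mixture at the new C11'=C12' bond should converge on all-E on heating and crystallisation.

Step 16
Reactants: 19 {(2E,4E)-5-[(1R,2R,5R)-2-hydroxy-5-(2-hydroxypropan-2-yl)-2-methylcyclopentyl]-3-methylpenta-2,4-dien-1-yl}triphenylphosphonium bromide; 25 apo-12'-lycopenal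
Product: 27 (all-E,2R,5R,6R)-2,6-cyclolycopene-1,5-diol (target), via ring-end ylide 26 (not isolated)
Conditions: NaOMe, CH2Cl2/MeOH, 0 °C to rt, argon, dark; then EtOH, reflux; crystallisation
Reagents that add atoms: none
Why: This Wittig olefination forms C11=C12, tolerates free tertiary hydroxyl groups under alkoxide conditions and touches no sp3 stereocentre, and heating the crude isomer mixture should take the unhindered Z bond to the thermodynamically preferred all-E polyene, which crystallises.

**Compound list**

1 | (2E)-3-methylpent-2-en-4-yn-1-ol | C#C/C(C)=C/CO | starting material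
2 | (2E)-3-methylpenta-2,4-dien-1-ol | C=C/C(C)=C/CO | intermediate
3 | 2,2,6-trimethyl-4H-1,3-dioxin-4-one | CC1=CC(=O)OC(C)(C)O1 | starting material
4 | acetylketene (formed in situ) | CC(=O)C=C=O | intermediate
5 | (2E)-3-methylpenta-2,4-dien-1-yl 3-oxobutanoate | C=C/C(C)=C/COC(=O)CC(C)=O | intermediate
6 | (2E)-3-methylpenta-2,4-dien-1-yl 2-diazo-3-oxobutanoate (formed in situ) | C=C/C(C)=C/COC(=O)C(=[N+]=[N-])C(C)=O | intermediate
7 | (2E)-3-methylpenta-2,4-dien-1-yl diazoacetate | C=C/C(C)=C/COC(=O)C=[N+]=[N-] | intermediate
8 | (1S,5R,6S)-6-ethenyl-6-methyl-3-oxabicyclo[3.1.0]hexan-2-one, vinyl exo | O=C3OC[C@@H]1[C@H]3[C@@]1(C)C=C | intermediate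
9 | (3aR,6aR)-4-methyl-3,3a,6,6a-tetrahydro-1H-cyclopenta[c]furan-1-one | O=C3OC[C@@H]1[C@H]3CC=C1C | intermediate
10 | (3aS,4R,6aR)-4-hydroperoxy-4-methylhexahydro-1H-cyclopenta[c]furan-1-one (formed in situ) | O=C3OC[C@@H]1[C@H]3CC[C@@]1(C)OO | intermediate
11 | (3aS,4R,6aR)-4-hydroxy-4-methylhexahydro-1H-cyclopenta[c]furan-1-one | O=C3OC[C@@H]1[C@H]3CC[C@@]1(C)O | intermediate
12 | (1R,2S,3R)-2-(hydroxymethyl)-3-(2-hydroxypropan-2-yl)-1-methylcyclopentan-1-ol | OC[C@@H]1[C@H](C(C)(C)O)CC[C@@]1(C)O | intermediate
13 | tris(triethylsilyl) ether of 12 | CC[Si](CC)(CC)OC[C@@H]1[C@H](C(C)(C)O[Si](CC)(CC)CC)CC[C@@]1(C)O[Si](CC)(CC)CC | intermediate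
14 | (1R,2R,5R)-2-methyl-2-(triethylsilyloxy)-5-[2-(triethylsilyloxy)propan-2-yl]cyclopentane-1-carbaldehyde | O=C[C@@H]1[C@H](C(C)(C)O[Si](CC)(CC)CC)CC[C@@]1(C)O[Si](CC)(CC)CC | intermediate
15 | dimethyl (2-oxopropyl)phosphonate | CC(=O)CP(=O)(OC)OC | starting material
16 | (3E)-4-{(1R,2R,5R)-2-methyl-2-(triethylsilyloxy)-5-[2-(triethylsilyloxy)propan-2-yl]cyclopentyl}but-3-en-2-one | CC(=O)/C=C/[C@@H]1[C@H](C(C)(C)O[Si](CC)(CC)CC)CC[C@@]1(C)O[Si](CC)(CC)CC | intermediate
17 | (1E)-1-{(1R,2R,5R)-2-methyl-2-(triethylsilyloxy)-5-[2-(triethylsilyloxy)propan-2-yl]cyclopentyl}-3-methylpenta-1,4-dien-3-ol, both carbinol epimers | C=CC(C)(O)/C=C/[C@@H]1[C@H](C(C)(C)O[Si](CC)(CC)CC)CC[C@@]1(C)O[Si](CC)(CC)CC | intermediate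
18 | bis(triethylsilyl) ether of salt 19 (formed in situ) | [Br-].c1ccccc1[P+](c1ccccc1)(c1ccccc1)C/C=C(C)/C=C/[C@@H]1[C@H](C(C)(C)O[Si](CC)(CC)CC)CC[C@@]1(C)O[Si](CC)(CC)CC | intermediate
19 | {(2E,4E)-5-[(1R,2R,5R)-2-hydroxy-5-(2-hydroxypropan-2-yl)-2-methylcyclopentyl]-3-methylpenta-2,4-dien-1-yl}triphenylphosphonium bromide | [Br-].c1ccccc1[P+](c1ccccc1)(c1ccccc1)C/C=C(C)/C=C/[C@@H]1[C@H](C(C)(C)O)CC[C@@]1(C)O | intermediate
20 | pseudoionone, (3E,5E)-6,10-dimethylundeca-3,5,9-trien-2-one | CC(=O)/C=C/C=C(C)/CCC=C(C)C | starting material
21 | (4E,6E)-3,7,11-trimethyldodeca-1,4,6,10-tetraen-3-ol, racemic | C=CC(C)(O)/C=C/C=C(C)/CCC=C(C)C | intermediate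
22 | [(2E,4E,6E)-3,7,11-trimethyldodeca-2,4,6,10-tetraen-1-yl]triphenylphosphonium bromide | [Br-].CC(C)=CCC/C(C)=C/C=C/C(C)=C/C[P+](c1ccccc1)(c1ccccc1)c1ccccc1 | intermediate
23 | (2E,4E,6E)-2,7-dimethylocta-2,4,6-trienedial | O=C/C(C)=C/C=C/C=C(C)/C=O | starting material
24 | ylide of 22 (formed in situ) | CC(C)=CCC/C(C)=C/C=C/C(C)=C/C=P(c1ccccc1)(c1ccccc1)c1ccccc1 | intermediate
25 | apo-12'-lycopenal, all-E | CC(C)=CCC/C(C)=C/C=C/C(C)=C/C=C/C(C)=C/C=C/C=C(C)/C=O | intermediate
26 | ylide of 19 (formed in situ) | c1ccccc1P(c1ccccc1)(c1ccccc1)=C/C=C(C)/C=C/[C@@H]1[C@H](C(C)(C)O)CC[C@@]1(C)O | intermediate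
27 | (all-E,2R,5R,6R)-2,6-cyclolycopene-1,5-diol | CC(C)=CCC/C(C)=C/C=C/C(C)=C/C=C/C(C)=C/C=C/C=C(C)/C=C/C=C(C)/C=C/[C@@H]1[C@H](C(C)(C)O)CC[C@@]1(C)O | target

**Step count**

Total step count: 16. Longest linear sequence: 13 steps (steps 1–12 and 16, from 1).

**Steps most likely to fail**

Step 5.
- **Risk:** Reversible homolysis may epimerise C5 faster than the ring expands. The endo-vinyl epimer can then drain away through a homodienyl hydrogen shift from the C7 methylene. Partial cleavage of C5–C6 would also erode the regiochemistry.

Step 10.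
- **Risk:** Slow olefination of the flanked aldehyde may leave time for epimerisation at C6 towards the less crowded trans arrangement, or for loss of the C5 silyloxy group by β-elimination.
- **Fallback:** Carbanion chemistry is avoided altogether. Setting out from 14, non-basic Takai-type methylenation with Zn, CH2I2 and Ti(OiPr)4 in THF would give the vinylcyclopentane in which CH=CH2 replaces the CHO of 14, with the configuration unchanged, F1. Cross-metathesis with methyl vinyl ketone (second-generation Hoveyda–Grubbs catalyst, CH2Cl2, 40 °C) would install the E enone and come back to the route at 16.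

Step 6.
- **Risk:** Capture of the nearly planar C5 radical by O2 may show poor facial selectivity.
- **Fallback:** A concerted oxygen transfer is followed by hydride opening. Setting out from 9, mCPBA with NaHCO3 in CH2Cl2 at 0 °C should deliver oxygen to the convex face and give the C4,C5-epoxy lactone F2. MeLi in Et2O at −78 °C would convert the lactone into the dimethyl carbinol and primary alcohol without touching the trisubstituted epoxide, giving the epoxy diol F3. LiEt3BH in THF would attack the secondary carbon C4 and leave the C5–O bond, and hence the C5 configuration, intact, coming back to the route at 12.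

**Further compounds**

F1 | step 10 | vinylcyclopentane, CH=CH2 in place of the CHO of 14, configuration unchanged | C=C[C@@H]1[C@H](C(C)(C)O[Si](CC)(CC)CC)CC[C@@]1(C)O[Si](CC)(CC)CC
F2 | step 6 | convex-face C4,C5-epoxide of lactone 9 | O=C3OC[C@@H]1[C@H]3C[C@H]2O[C@@]12C
F3 | step 6 | epoxy diol from F2 (C1 dimethyl carbinol, C7 primary alcohol, epoxide retained) | OC[C@@H]1[C@H](C(C)(C)O)C[C@H]2O[C@@]12C
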